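The dihydrobenzofuran is cut at two bonds, C2–aryl (syringyl ring C) and C3–C3a (ring A), with O1 on C2 replaced by boron. The route exploits the C2–C3–CH2OH three-carbon unit, which carries ring C on C2, ring A (through C3a) on C3 and an oxygen (O1 of ring B) on C2. One palladium-catalysed conjunctive coupling of an (E)-3-silyloxypropenyl boronate, a syringyllithium and a ring A aryl iodide forms both C–C bonds and both stereocentres. The boronate is used as its B(mac) ester, because beta-substituted pinacol esters drift to Suzuki coupling. Oxidation, debenzylation, acid-mediated closure of ring B and a Doebner condensation complete the route.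

Key step: step 6

Labels: benzofuran numbering (O1, C2, C3, C3a); ring A is the benzo ring, ring B the dihydrofuran ring, ring C the syringyl ring. The target is (2S,3R), trans.

Assumption: the (Rp,Rp) enantiomer of the ferrocenyl bisphosphine is taken to bind the alkene face that leads to the (1S,2R) boronate; if the sense proves opposite, the mirror-image ligand is used and nothing else changes.

Step 1
Reactants: 1 acenaphthylene-1,2-dione
Product: 2 (1R,2S)-1,2-dimethyl-1,2-dihydroacenaphthylene-1,2-diol (cis meso diol; mac diol)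
Conditions: AlMe3 (3 equiv), toluene, 0 °C → rt; then aq. HCl; recrystallisation
Reagents that add atoms: trimethylaluminium, C[Al](C)C
Why: Twofold 1,2-addition of methyl to the 1,2-dione, in which the second methyl should enter the planar ring anti to the bulky aluminium alkoxide so that both hydroxyls lie on one face (cis, meso, no absolute configuration to set); crystallisation should remove any trans diol.

Step 2
Reactants: 3 tert-butyldimethyl(prop-2-yn-1-yloxy)silane; 4 catecholborane; 2 mac diol
Product: 6 (E)-3-(tert-butyldimethylsilyloxy)prop-1-enylboronic acid B(mac) ester (cyclic boronate of diol 2), via catechol alkenylboronate 5 (not isolated)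
Conditions: 4 (1.05 equiv), neat, 70 °C; then 2, THF, rt; dilute aq. NaOH wash
Reagents that add atoms: none
Why: Uncatalysed syn hydroboration of the terminal alkyne puts boron on the terminal carbon and gives the E alkene, and the labile catechol ester then exchanges with the aliphatic cis diol (transesterification) to the chromatography-stable B(mac) ester.

Step 3
Reactants: 7 4-bromo-2,6-dimethoxyphenol
Product: 8 2-(benzyloxy)-5-bromo-1,3-dimethoxybenzene
Conditions: BnBr, K2CO3, DMF, rt
Reagents that add atoms: benzyl bromide, BrCc1ccccc1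
Why: Williamson ether synthesis, in which the phenoxide formed with K2CO3 displaces bromide from benzyl bromide and the aryl bromide is inert.

Step 4
Reactants: 9 5-iodovanillin (4-hydroxy-3-iodo-5-methoxybenzaldehyde)
Product: 10 4-(benzyloxy)-3-iodo-5-methoxybenzaldehyde
Conditions: BnBr, K2CO3, DMF, rt
Reagents that add atoms: benzyl bromide, BrCc1ccccc1
Why: Williamson ether synthesis on the phenol; aldehyde and aryl iodide do not react with carbonate or benzyl bromide.

Step 5
Reactants: 10 4-(benzyloxy)-3-iodo-5-methoxybenzaldehyde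
Product: 11 2-[4-(benzyloxy)-3-iodo-5-methoxyphenyl]-1,3-dioxolane
Conditions: HOCH2CH2OH, TsOH·H2O (cat.), toluene, reflux, Dean–Stark
Reagents that add atoms: ethylene glycol, OCCO
Why: Acid-catalysed acetalisation driven by azeotropic removal of water masks the aldehyde against the ate complex of step 6, while benzyl ether and aryl iodide are unaffected.

Step 6
Reactants: 8 2-(benzyloxy)-5-bromo-1,3-dimethoxybenzene; 6 (E)-3-(tert-butyldimethylsilyloxy)prop-1-enylboronic acid B(mac) ester; 11 2-[4-(benzyloxy)-3-iodo-5-methoxyphenyl]-1,3-dioxolane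
Product: 14 [(1S,2R)-1-[4-(benzyloxy)-3,5-dimethoxyphenyl]-2-[2-(benzyloxy)-5-(1,3-dioxolan-2-yl)-3-methoxyphenyl]-3-(tert-butyldimethylsilyloxy)propyl]boronic acid B(mac) ester, via [4-(benzyloxy)-3,5-dimethoxyphenyl]lithium 12 (not isolated), via lithium ate complex 13 (not isolated)
Conditions: 8, n-BuLi (1.0 equiv), THF, −78 °C; 6, −78 °C → rt; then 11, Pd(OAc)2 (3 mol%), (Rp,Rp)-MandyPhos Fe[C5H3(PPh2)(CH(NMe2)Ph)]2 (3.6 mol%), KOTf (2 equiv), THF, 45 °C
Reagents that add atoms: none
Why: Bromine–lithium exchange gives aryllithium 12, which adds to the boron of 6 to give the four-coordinate ate complex 13; zerovalent palladium, formed in the flask from Pd(OAc)2 and the bisphosphine, inserts into the carbon–iodine bond of 11, and once KOTf has removed iodide as KI the cationic arylpalladium binds the alkene of 13 and triggers a 1,2-shift of the syringyl group from boron to the alpha-carbon (C2), anti to palladium arriving at the beta-carbon (C3), after which C–C reductive elimination joins C3 to C3a of ring A. The closest known reaction type is the enantioselective palladium-catalysed conjunctive cross-coupling of alkenylboron ate complexes with aryl electrophiles, in its variant for beta-substituted alkenyl B(mac) esters. No ring is closed. C3 is controlled by the ligand, which selects the alkene face that palladium binds, and C2 follows from the E geometry and the anti relationship of migration and palladation, so ring C and ring A add anti and boron sits where O1 will be. The step needs the metallate shift to win over direct Suzuki-type transfer of an organic group from boron to palladium, which the mac diol secures because its shielded oxygens disfavour the Pd–O–B bridge that transmetalation requires, and it needs a halide-free palladium centre, which KOTf secures. Beta-hydride elimination from the C3–palladium intermediate should be outrun by reductive elimination on the wide-bite-angle ligand, and acetal, benzyl ethers and silyl ether are inert.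

Step 7
Reactants: 14 [(1S,2R)-1-[4-(benzyloxy)-3,5-dimethoxyphenyl]-2-[2-(benzyloxy)-5-(1,3-dioxolan-2-yl)-3-methoxyphenyl]-3-(tert-butyldimethylsilyloxy)propyl]boronic acid B(mac) ester
Product: 15 (1S,2R)-1-[4-(benzyloxy)-3,5-dimethoxyphenyl]-2-[2-(benzyloxy)-5-(1,3-dioxolan-2-yl)-3-methoxyphenyl]-3-(tert-butyldimethylsilyloxy)propan-1-ol
Conditions: 30% aq. H2O2, 3 M aq. NaOH, THF, 0 °C → rt
Reagents that add atoms: hydrogen peroxide, OO
Why: Alkaline peroxide oxidation of a boronic ester, in which hydroperoxide adds to boron and the benzylic carbon migrates to oxygen with retention, so C1 keeps its configuration while silyl ether, acetal and benzyl ethers are untouched.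

Step 8
Reactants: 15 (1S,2R)-1-[4-(benzyloxy)-3,5-dimethoxyphenyl]-2-[2-(benzyloxy)-5-(1,3-dioxolan-2-yl)-3-methoxyphenyl]-3-(tert-butyldimethylsilyloxy)propan-1-ol
Product: 16 (1S,2R)-3-(tert-butyldimethylsilyloxy)-2-[5-(1,3-dioxolan-2-yl)-2-hydroxy-3-methoxyphenyl]-1-(4-hydroxy-3,5-dimethoxyphenyl)propan-1-ol
Conditions: H2 (1 atm), 10% Pd/C, EtOAc, rt; crude product carried on
Reagents that add atoms: none
Why: Catalytic hydrogenolysis cleaves both aryl benzyl ethers, and in a neutral aprotic solvent the secondary benzylic alcohol, the silyl ether and the dioxolane should survive.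

Step 9
Reactants: 16 (1S,2R)-3-(tert-butyldimethylsilyloxy)-2-[5-(1,3-dioxolan-2-yl)-2-hydroxy-3-methoxyphenyl]-1-(4-hydroxy-3,5-dimethoxyphenyl)propan-1-ol
Product: 19 (2S,3R)-2-(4-hydroxy-3,5-dimethoxyphenyl)-3-(hydroxymethyl)-7-methoxy-2,3-dihydro-1-benzofuran-5-carbaldehyde, via triol aldehyde 17 (not isolated), via para-quinone methide 18 (not isolated)
Conditions: 2 M aq. HCl, THF, rt → 40 °C
Reagents that add atoms: water, O
Why: Aqueous acid should hydrolyse the dioxolane and the primary silyl ether and ionise the 4-hydroxybenzylic alcohol to a para-quinone methide, which the ring A phenol captures in a 5-exo-trig 1,6-addition (acid-mediated phenylcoumaran closure); the closure is reversible, so C2 is re-set trans to the untouched C3 substituent, the arrangement that keeps aryl and hydroxymethyl on opposite faces of ring B.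

Step 10
Reactants: 19 (2S,3R)-2-(4-hydroxy-3,5-dimethoxyphenyl)-3-(hydroxymethyl)-7-methoxy-2,3-dihydro-1-benzofuran-5-carbaldehyde
Product: 21 (2E)-3-[(2S,3R)-2-(4-hydroxy-3,5-dimethoxyphenyl)-3-(hydroxymethyl)-7-methoxy-2,3-dihydro-1-benzofuran-5-yl]prop-2-enoic acid (target), via arylidenemalonic acid 20 (not isolated)
Conditions: CH2(CO2H)2 (3 equiv), pyridine, piperidine (cat.), 70 → 90 °C
Reagents that add atoms: malonic acid, OC(=O)CC(=O)O
Why: Knoevenagel–Doebner condensation, in which the aldehyde condenses with malonic acid and the arylidenemalonic acid loses CO2 in pyridine to give the thermodynamically favoured E acrylic acid; the pyridinium malonate buffer should keep the syringyl phenol largely protonated, so that the benzylic ether at C2 stays closed.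

Compound list
1 | acenaphthylene-1,2-dione (acenaphthoquinone) | O=C1C(=O)c2cccc3cccc1c23 | starting material
2 | (1R,2S)-1,2-dimethyl-1,2-dihydroacenaphthylene-1,2-diol (cis, meso; mac diol) | C[C@]1(O)c2cccc3cccc(c23)[C@@]1(C)O | intermediate
3 | tert-butyldimethyl(prop-2-yn-1-yloxy)silane | C#CCO[Si](C)(C)C(C)(C)C | starting material
4 | catecholborane (1,3,2-benzodioxaborole) | B1Oc2ccccc2O1 | starting material
5 | (E)-{[3-(1,3,2-benzodioxaborol-2-yl)prop-2-en-1-yl]oxy}(tert-butyl)dimethylsilane | CC(C)(C)[Si](C)(C)OC/C=C/B1Oc2ccccc2O1 | intermediate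
6 | (E)-3-(tert-butyldimethylsilyloxy)prop-1-enylboronic acid B(mac) ester (cyclic ester with diol 2) | CC(C)(C)[Si](C)(C)OC/C=C/B1O[C@@]2(C)c3cccc4cccc(c34)[C@@]2(C)O1 | intermediate
7 | 4-bromo-2,6-dimethoxyphenol | COc1cc(Br)cc(OC)c1O | starting material
8 | 2-(benzyloxy)-5-bromo-1,3-dimethoxybenzene | COc1cc(Br)cc(OC)c1OCc1ccccc1 | intermediate
9 | 5-iodovanillin (4-hydroxy-3-iodo-5-methoxybenzaldehyde) | COc1cc(C=O)cc(I)c1O | starting material
10 | 4-(benzyloxy)-3-iodo-5-methoxybenzaldehyde | COc1cc(C=O)cc(I)c1OCc1ccccc1 | intermediate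
11 | 2-[4-(benzyloxy)-3-iodo-5-methoxyphenyl]-1,3-dioxolane | COc1cc(C2OCCO2)cc(I)c1OCc1ccccc1 | intermediate
12 | [4-(benzyloxy)-3,5-dimethoxyphenyl]lithium | [Li]c1cc(OC)c(OCc2ccccc2)c(OC)c1 | intermediate
13 | lithium ate complex of 6 with the aryl group of 12 on boron (configuration at boron not defined) | [Li+].CC(C)(C)[Si](C)(C)OC/C=C/[B-]1(c2cc(OC)c(OCc3ccccc3)c(OC)c2)O[C@@]2(C)c3cccc4cccc(c34)[C@@]2(C)O1 | intermediate
14 | [(1S,2R)-1-[4-(benzyloxy)-3,5-dimethoxyphenyl]-2-[2-(benzyloxy)-5-(1,3-dioxolan-2-yl)-3-methoxyphenyl]-3-(tert-butyldimethylsilyloxy)propyl]boronic acid B(mac) ester | COc1cc([C@@H](B2O[C@@]3(C)c4cccc5cccc(c45)[C@@]3(C)O2)[C@@H](CO[Si](C)(C)C(C)(C)C)c2cc(C3OCCO3)cc(OC)c2OCc2ccccc2)cc(OC)c1OCc1ccccc1 | intermediate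
15 | (1S,2R)-1-[4-(benzyloxy)-3,5-dimethoxyphenyl]-2-[2-(benzyloxy)-5-(1,3-dioxolan-2-yl)-3-methoxyphenyl]-3-(tert-butyldimethylsilyloxy)propan-1-ol | COc1cc([C@@H](O)[C@@H](CO[Si](C)(C)C(C)(C)C)c2cc(C3OCCO3)cc(OC)c2OCc2ccccc2)cc(OC)c1OCc1ccccc1 | intermediate
16 | (1S,2R)-3-(tert-butyldimethylsilyloxy)-2-[5-(1,3-dioxolan-2-yl)-2-hydroxy-3-methoxyphenyl]-1-(4-hydroxy-3,5-dimethoxyphenyl)propan-1-ol | COc1cc([C@@H](O)[C@@H](CO[Si](C)(C)C(C)(C)C)c2cc(C3OCCO3)cc(OC)c2O)cc(OC)c1O | intermediate
17 | 3-[(1S,2R)-1,3-dihydroxy-1-(4-hydroxy-3,5-dimethoxyphenyl)propan-2-yl]-4-hydroxy-5-methoxybenzaldehyde | COc1cc([C@@H](O)[C@@H](CO)c2cc(C=O)cc(OC)c2O)cc(OC)c1O | intermediate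
18 | 3-[(2R)-1-(3,5-dimethoxy-4-oxocyclohexa-2,5-dien-1-ylidene)-3-hydroxypropan-2-yl]-4-hydroxy-5-methoxybenzaldehyde | COC1=CC(=C[C@@H](CO)c2cc(C=O)cc(OC)c2O)C=C(OC)C1=O | intermediate
19 | (2S,3R)-2-(4-hydroxy-3,5-dimethoxyphenyl)-3-(hydroxymethyl)-7-methoxy-2,3-dihydro-1-benzofuran-5-carbaldehyde | COc1cc([C@H]2Oc3c(OC)cc(C=O)cc3[C@@H]2CO)cc(OC)c1O | intermediate
20 | 2-{[(2S,3R)-2-(4-hydroxy-3,5-dimethoxyphenyl)-3-(hydroxymethyl)-7-methoxy-2,3-dihydro-1-benzofuran-5-yl]methylidene}propanedioic acid | COc1cc([C@H]2Oc3c(OC)cc(C=C(C(=O)O)C(=O)O)cc3[C@@H]2CO)cc(OC)c1O | intermediate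
21 | (2E)-3-[(2S,3R)-2-(4-hydroxy-3,5-dimethoxyphenyl)-3-(hydroxymethyl)-7-methoxy-2,3-dihydro-1-benzofuran-5-yl]prop-2-enoic acid | COc1cc([C@H]2Oc3c(OC)cc(/C=C/C(=O)O)cc3[C@@H]2CO)cc(OC)c1O | target

Total step count: 10 steps.
Longest linear sequence: 7 steps (steps 4, 5, 6, 7, 8, 9, 10; the branch through steps 1 and 2 is equally long).

Steps most likely to fail

1. Step 6. What may go wrong: direct transfer of the aryl or alkenyl group from boron to palladium (Suzuki-type coupling) outpaces the metallate shift, residual iodide stalls catalyst turnover, or the ortho-benzyloxy group erodes facial selectivity. The fallback gives up the metallate shift and builds the same array by an auxiliary-controlled aldol reaction; it sets out from 11 and 8 and returns at 15. Coupling of 11 with BrZnCH2CO2Et (Pd(dba)2, XPhos, THF, 50 °C) should give ethyl 2-[2-(benzyloxy)-5-(1,3-dioxolan-2-yl)-3-methoxyphenyl]acetate F1, and LiOH in THF/water, with work-up at pH 4–5, the acid 2-[2-(benzyloxy)-5-(1,3-dioxolan-2-yl)-3-methoxyphenyl]acetic acid F2. Activation with pivaloyl chloride/Et3N and acylation of (4S)-4-benzyl-1,3-oxazolidin-2-one in the presence of LiCl should give the imide (4S)-4-benzyl-3-{[2-(benzyloxy)-5-(1,3-dioxolan-2-yl)-3-methoxyphenyl]acetyl}-1,3-oxazolidin-2-one F3. Lithiation of 8 (n-BuLi, THF, −78 °C, through 12) and quenching with DMF gives 4-(benzyloxy)-3,5-dimethoxybenzaldehyde F4. Evans boron aldol reaction of F3 with F4 (Bu2BOTf, i-Pr2NEt, CH2Cl2, −78 → 0 °C) should give the (2S,3S) syn aldol adduct F5, in which the auxiliary fixes the carbon that becomes C3. LiBH4 in THF/water removes the auxiliary and gives (1S,2R)-1-[4-(benzyloxy)-3,5-dimethoxyphenyl]-2-[2-(benzyloxy)-5-(1,3-dioxolan-2-yl)-3-methoxyphenyl]propane-1,3-diol F6. TBSCl/imidazole in CH2Cl2 at 0 °C silylates the primary hydroxyl selectively and gives 15.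

2. Step 9. What may go wrong: the benzylic cation or quinone methide loses the C3 proton (stilbene formation, which erases C3) or oligomerises before the phenol closes, or closure stops at a cis/trans mixture. The fallback generates the quinone methide under base, where the ring A phenoxide is the trap, and deprotects afterwards; it sets out from 16 and returns at 19. Ac2O, pyridine and DMAP (cat.) give the triacetate (1S,2R)-1-(4-acetoxy-3,5-dimethoxyphenyl)-2-[2-acetoxy-5-(1,3-dioxolan-2-yl)-3-methoxyphenyl]-3-(tert-butyldimethylsilyloxy)propyl acetate F7. K2CO3 in MeOH at 0 °C cleaves the two aryl acetates, and the syringyl phenoxide expels the benzylic acetate to give the silyl- and acetal-protected quinone methide F8 (not isolated). The ring A phenoxide closes this to tert-butyl{[(2S,3R)-5-(1,3-dioxolan-2-yl)-2-(4-hydroxy-3,5-dimethoxyphenyl)-7-methoxy-2,3-dihydro-1-benzofuran-3-yl]methoxy}dimethylsilane F9, trans for the same reason as in the main route. Brief treatment with 1 M aq. HCl in THF at 0 °C → rt removes dioxolane and silyl ether and gives 19.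

3. Step 10. What may go wrong: base-induced opening of ring B from the syringyl phenoxide (retro-1,6-addition to the quinone methide), which would lead to epimerisation or alkene formation at C3, or sluggish decarboxylation. The fallback installs the side chain under neutral conditions in two steps; it sets out from 19 and returns at 21. Wittig olefination with allyl (triphenylphosphoranylidene)acetate in toluene at 60 °C should give the E ester allyl (2E)-3-[(2S,3R)-2-(4-hydroxy-3,5-dimethoxyphenyl)-3-(hydroxymethyl)-7-methoxy-2,3-dihydro-1-benzofuran-5-yl]prop-2-enoate F10. Pd(PPh3)4 (zerovalent palladium, cat.) with morpholine in THF at rt transfers the allyl group to the amine and gives 21.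

Further compounds
F1 | step 6 | ethyl 2-[2-(benzyloxy)-5-(1,3-dioxolan-2-yl)-3-methoxyphenyl]acetate | CCOC(=O)Cc1cc(C2OCCO2)cc(OC)c1OCc1ccccc1
F2 | step 6 | 2-[2-(benzyloxy)-5-(1,3-dioxolan-2-yl)-3-methoxyphenyl]acetic acid | OC(=O)Cc1cc(C2OCCO2)cc(OC)c1OCc1ccccc1
F3 | step 6 | (4S)-4-benzyl-3-{[2-(benzyloxy)-5-(1,3-dioxolan-2-yl)-3-methoxyphenyl]acetyl}-1,3-oxazolidin-2-one | O=C(Cc1cc(C2OCCO2)cc(OC)c1OCc1ccccc1)N1[C@@H](Cc2ccccc2)COC1=O
F4 | step 6 | 4-(benzyloxy)-3,5-dimethoxybenzaldehyde | COc1cc(C=O)cc(OC)c1OCc1ccccc1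
F5 | step 6 | (4S)-4-benzyl-3-{(2S,3S)-3-[4-(benzyloxy)-3,5-dimethoxyphenyl]-2-[2-(benzyloxy)-5-(1,3-dioxolan-2-yl)-3-methoxyphenyl]-3-hydroxypropanoyl}-1,3-oxazolidin-2-one | COc1cc([C@@H](O)[C@@H](C(=O)N2[C@@H](Cc3ccccc3)COC2=O)c2cc(C3OCCO3)cc(OC)c2OCc2ccccc2)cc(OC)c1OCc1ccccc1
F6 | step 6 | (1S,2R)-1-[4-(benzyloxy)-3,5-dimethoxyphenyl]-2-[2-(benzyloxy)-5-(1,3-dioxolan-2-yl)-3-methoxyphenyl]propane-1,3-diol | COc1cc([C@@H](O)[C@@H](CO)c2cc(C3OCCO3)cc(OC)c2OCc2ccccc2)cc(OC)c1OCc1ccccc1
F7 | step 9 | (1S,2R)-1-(4-acetoxy-3,5-dimethoxyphenyl)-2-[2-acetoxy-5-(1,3-dioxolan-2-yl)-3-methoxyphenyl]-3-(tert-butyldimethylsilyloxy)propyl acetate | COc1cc([C@@H](OC(C)=O)[C@@H](CO[Si](C)(C)C(C)(C)C)c2cc(C3OCCO3)cc(OC)c2OC(C)=O)cc(OC)c1OC(C)=O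
F8 | step 9 | 4-[(2R)-3-(tert-butyldimethylsilyloxy)-2-[5-(1,3-dioxolan-2-yl)-2-hydroxy-3-methoxyphenyl]propylidene]-2,6-dimethoxycyclohexa-2,5-dien-1-one | COC1=CC(=C[C@@H](CO[Si](C)(C)C(C)(C)C)c2cc(C3OCCO3)cc(OC)c2O)C=C(OC)C1=O
F9 | step 9 | tert-butyl{[(2S,3R)-5-(1,3-dioxolan-2-yl)-2-(4-hydroxy-3,5-dimethoxyphenyl)-7-methoxy-2,3-dihydro-1-benzofuran-3-yl]methoxy}dimethylsilane | COc1cc([C@H]2Oc3c(OC)cc(C4OCCO4)cc3[C@@H]2CO[Si](C)(C)C(C)(C)C)cc(OC)c1O
F10 | step 10 | allyl (2E)-3-[(2S,3R)-2-(4-hydroxy-3,5-dimethoxyphenyl)-3-(hydroxymethyl)-7-methoxy-2,3-dihydro-1-benzofuran-5-yl]prop-2-enoate | COc1cc([C@H]2Oc3c(OC)cc(/C=C/C(=O)OCC=C)cc3[C@@H]2CO)cc(OC)c1O
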